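**Retrosynthetic overview**

- Ring labels: A is the benzene ring with the acetyl group, B its pyran ring (O1, C2, C3, C4, C4a, C8a), C the dimethoxybenzene ring, D its pyran ring. Ring B is cut across C4=C3 and O1–C2. This gives salicylaldehyde 4 (ring A complete) and alkenyltrifluoroborate 16, which carries C2 with its two methyl groups, C3, the stereocentre and rings C and D.
- Enabling feature: O1 sits on C8a, ortho to C4a, which carries C4. C4 as an iminium carbon therefore accepts C3 from boron held on a flanking phenoxide, and the ortho-quinone methide O1=C8a–C4a=C4 that follows closes onto C2. The second flanking oxygen (on C5) is tied to the C6 acetyl group by a hydrogen bond and stays a hydroxyl.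
- 16 comes from the (R)-benzylic boronate 12 by stereoretentive insertion of a dimethylvinylidene unit into the C–B bond. 12 comes from asymmetric hydroboration of styrene 11, so the only stereocentre is set by catalyst control and then carried unchanged.
- Order of ring formation: rings A and C are bought as benzene rings. Ring D is made first (propargyl Claisen cascade on the symmetric phenol 5) and ring B last, in the convergent final step. 4 is made from symmetric 1 by O-methylation and C-acetylation, and no protecting group is used.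

Key step: step 9

Assumptions: (S)-DTBM-SEGPHOS is taken as the ligand enantiomer that delivers the R boronate in step 6 (the other enantiomer is used if the sense proves opposite); 13 is taken as a catalogue compound.

**Route**

Step 1
Reactants: 1 2,4,6-trihydroxybenzaldehyde
Product: 2 2,6-dihydroxy-4-methoxybenzaldehyde
Conditions: Me2SO4 (1.0 equiv), K2CO3 (1.05 equiv), acetone, 0 °C to rt
Reagents that add atoms: dimethyl sulfate, COS(=O)(=O)OC
Why: Williamson-type O-methylation with a hard electrophile and a weak base should take the hydroxyl para to the formyl group, which is the most acidic one and the only one not tied to the carbonyl oxygen by a hydrogen bond.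

Step 2
Reactants: 2 2,6-dihydroxy-4-methoxybenzaldehyde
Product: 4 3-acetyl-2,6-dihydroxy-4-methoxybenzaldehyde, via difluoroboron chelate 3 (not isolated)
Conditions: Ac2O (1.5 equiv), BF3·OEt2 (3 equiv), 60 °C; then MeOH–H2O, 60 °C
Reagents that add atoms: acetic anhydride, CC(=O)OC(C)=O
Why: Friedel–Crafts C-acylation of a phloroglucinol-type ring (directly or by O-acylation and Fries shift) is standard under these conditions even when one acyl group is already present, and because the two open ring positions of 2 are mirror images of each other only one C-acetyl isomer, held as chelate 3 until hydrolysis, can form.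

Step 3
Reactants: 5 4-hydroxy-2,6-dimethoxybenzaldehyde; 6 3-chloro-3-methylbut-1-yne
Product: 7 2,6-dimethoxy-4-[(2-methylbut-3-yn-2-yl)oxy]benzaldehyde
Conditions: K2CO3, KI (cat.), CuI (cat.), acetone, reflux
Reagents that add atoms: none
Why: Copper-assisted alkylation of a phenoxide by a tertiary propargylic chloride is the standard entry to aryl 1,1-dimethylpropargyl ethers and tolerates the para-formyl group.

Step 4
Reactants: 7 2,6-dimethoxy-4-[(2-methylbut-3-yn-2-yl)oxy]benzaldehyde
Product: 10 5,7-dimethoxy-2,2-dimethyl-2H-chromene-6-carbaldehyde, via allenylphenol 8 (not isolated), via ortho-quinone methide 9 (not isolated)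
Conditions: N,N-diethylaniline, 180 °C
Reagents that add atoms: none
Why: Thermal aromatic propargyl Claisen rearrangement gives allenylphenol 8, whose 1,5-hydrogen shift to ortho-quinone methide 9 and oxa-6π electrocyclisation close ring D, and since both ortho positions of 7 are equivalent a single chromene should result.

Step 5
Reactants: 10 5,7-dimethoxy-2,2-dimethyl-2H-chromene-6-carbaldehyde
Product: 11 6-ethenyl-5,7-dimethoxy-2,2-dimethyl-2H-chromene
Conditions: Ph3PCH3Br, KOtBu, THF, 0 °C to rt
Reagents that add atoms: methyltriphenylphosphonium bromide, C[P+](c1ccccc1)(c1ccccc1)c1ccccc1.[Br-]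
Why: Wittig methylenation with the unstabilised ylide is reliable for di-ortho-alkoxy benzaldehydes, and the basic medium suits the acid-sensitive electron-rich styrene, which is used without delay.

Step 6
Reactants: 11 6-ethenyl-5,7-dimethoxy-2,2-dimethyl-2H-chromene
Product: 12 2-[(1R)-1-(5,7-dimethoxy-2,2-dimethyl-2H-chromen-6-yl)ethyl]-4,4,5,5-tetramethyl-1,3,2-dioxaborolane
Conditions: CuCl (3 mol %), NaOtBu (6 mol %), (S)-DTBM-SEGPHOS (3.3 mol %), HBpin (1.2 equiv), toluene, rt
Reagents that add atoms: pinacolborane, CC1(C)OBOC1(C)C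
Why: In this copper hydride catalysed Markovnikov hydroboration of a vinylarene the ligated CuH adds across the terminal alkene to give the benzylic copper species, the chiral bisphosphine fixes the face of insertion and so the R configuration of the new centre, σ-bond metathesis with HBpin proceeds with retention, and the 1,2-disubstituted alkene of ring D next to a quaternary carbon should insert far more slowly.

Step 7
Reactants: 12 2-[(1R)-1-(5,7-dimethoxy-2,2-dimethyl-2H-chromen-6-yl)ethyl]-4,4,5,5-tetramethyl-1,3,2-dioxaborolane; 13 1,1-dibromo-2-methylprop-1-ene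
Product: 15 2-[(4S)-4-(5,7-dimethoxy-2,2-dimethyl-2H-chromen-6-yl)-2-methylpent-2-en-3-yl]-4,4,5,5-tetramethyl-1,3,2-dioxaborolane, via lithium boronate complex 14 (not isolated)
Conditions: 13 (1.4 equiv), n-BuLi (1.3 equiv), THF–Et2O–pentane, −110 °C; then 12, −110 to −78 °C; then rt
Reagents that add atoms: none
Why: In this Matteson-type homologation with an alkylidene carbenoid, 1-bromo-2-methylprop-1-enyllithium adds to boron to give complex 14 and on warming the benzylic carbon migrates from boron to the carbenoid carbon with loss of bromide and with retention at the migrating centre (the known course of 1,2-metallate rearrangements of α-haloalkenyl boronate complexes), while the two identical methyl groups remove any question of alkene geometry.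

Step 8
Reactants: 15 2-[(4S)-4-(5,7-dimethoxy-2,2-dimethyl-2H-chromen-6-yl)-2-methylpent-2-en-3-yl]-4,4,5,5-tetramethyl-1,3,2-dioxaborolane
Product: 16 potassium [(4S)-4-(5,7-dimethoxy-2,2-dimethyl-2H-chromen-6-yl)-2-methylpent-2-en-3-yl]trifluoroborate
Conditions: KHF2 (aq., 4 equiv), MeOH, rt
Reagents that add atoms: potassium hydrogen difluoride, F.[F-].[K+]
Why: Conversion of a pinacol boronic ester into the potassium trifluoroborate with KHF2 is general and gives the boron species that enters the Petasis step readily.

Step 9
Reactants: 4 3-acetyl-2,6-dihydroxy-4-methoxybenzaldehyde; 16 potassium [(4S)-4-(5,7-dimethoxy-2,2-dimethyl-2H-chromen-6-yl)-2-methylpent-2-en-3-yl]trifluoroborate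
Product: 20 1-{5-hydroxy-7-methoxy-3-[(1S)-1-(5,7-dimethoxy-2,2-dimethyl-2H-chromen-6-yl)ethyl]-2,2-dimethyl-2H-chromen-6-yl}ethan-1-one, via iminium phenoxide 17 (not isolated), via allylic amine 18 (not isolated), via oxatriene 19 (not isolated)
Conditions: 4 (1.0 equiv), 16 (1.3 equiv), Bn2NH (40 mol %), DMF, 80 °C, argon
Reagents that add atoms: none
Why: Dibenzylamine condenses with the formyl group of 4 (the chelated aryl ketone stays out) to give iminium phenoxide 17, the trifluoroborate exchanges fluoride for a flanking phenoxide, and the resulting borate hands its alkenyl carbon C3 to the iminium carbon C4 within a six-membered array (Petasis borono-Mannich reaction), the two methyl groups on C2 stabilising the positive charge that builds up there during ipso attack. Amine 18 then expels dibenzylamine, which returns to the cycle, to give the ortho-quinone methide 19 (O1=C8a–C4a=C4–C3=C2), and this 1-oxatriene closes ring B by thermal disrotatory oxa-6π electrocyclisation between O1 and C2, which restores the aromaticity of ring A. The closest known reaction type is the amine-promoted condensation of salicylaldehydes with alkenylboronic acids or potassium alkenyltrifluoroborates to 2H-chromenes. No stereocentre is made (the aminated C4 of 18 is lost on elimination and C2 carries two methyl groups), and the existing centre, which bears no leaving group and is not deprotonated by a secondary amine, should pass through unchanged. The selectivity needed is closure through the oxygen on C8a and not through the one on C5: the C5 hydroxyl is held in a hydrogen bond to the C6 acetyl oxygen, so it stays a hydroxyl in 19 and only the wanted product keeps that chelate, and because the electrocyclisation is reversible on heating a misclosed isomer can reopen and drain to 20.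

**Compound list**

1 | 2,4,6-trihydroxybenzaldehyde | O=Cc1c(O)cc(O)cc1O | starting material
2 | 2,6-dihydroxy-4-methoxybenzaldehyde | COc1cc(O)c(C=O)c(O)c1 | intermediate
3 | difluoroboron chelate of 4 (boron bridging the acetyl oxygen and the oxygen between acetyl and formyl; not isolated) | CC1=[O+][B-](F)(F)Oc2c1c(OC)cc(O)c2C=O | intermediate
4 | 3-acetyl-2,6-dihydroxy-4-methoxybenzaldehyde | COc1cc(O)c(C=O)c(O)c1C(C)=O | intermediate
5 | 4-hydroxy-2,6-dimethoxybenzaldehyde | COc1cc(O)cc(OC)c1C=O | starting material
6 | 3-chloro-3-methylbut-1-yne | CC(C)(Cl)C#C | starting material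
7 | 2,6-dimethoxy-4-[(2-methylbut-3-yn-2-yl)oxy]benzaldehyde | COc1cc(OC(C)(C)C#C)cc(OC)c1C=O | intermediate
8 | 4-hydroxy-2,6-dimethoxy-3-(3-methylbuta-1,2-dien-1-yl)benzaldehyde (allenylphenol; not isolated) | COc1cc(O)c(C=C=C(C)C)c(OC)c1C=O | intermediate
9 | 2,6-dimethoxy-3-(3-methylbut-2-en-1-ylidene)-4-oxocyclohexa-1,5-diene-1-carbaldehyde (ortho-quinone methide; not isolated) | O=C1C=C(OC)C(C=O)=C(OC)C1=CC=C(C)C | intermediate
10 | 5,7-dimethoxy-2,2-dimethyl-2H-chromene-6-carbaldehyde | COc1cc2c(c(OC)c1C=O)C=CC(C)(C)O2 | intermediate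
11 | 6-ethenyl-5,7-dimethoxy-2,2-dimethyl-2H-chromene | COc1cc2c(c(OC)c1C=C)C=CC(C)(C)O2 | intermediate
12 | 2-[(1R)-1-(5,7-dimethoxy-2,2-dimethyl-2H-chromen-6-yl)ethyl]-4,4,5,5-tetramethyl-1,3,2-dioxaborolane | C[C@@H](B1OC(C)(C)C(C)(C)O1)c1c(OC)cc2c(c1OC)C=CC(C)(C)O2 | intermediate
13 | 1,1-dibromo-2-methylprop-1-ene | CC(C)=C(Br)Br | starting material
14 | lithium (1-bromo-2-methylprop-1-en-1-yl)[(1R)-1-(5,7-dimethoxy-2,2-dimethyl-2H-chromen-6-yl)ethyl](pinacolato)borate (not isolated) | [Li+].CC(C)=C(Br)[B-]1(OC(C)(C)C(C)(C)O1)[C@H](C)c1c(OC)cc2c(c1OC)C=CC(C)(C)O2 | intermediate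
15 | 2-[(4S)-4-(5,7-dimethoxy-2,2-dimethyl-2H-chromen-6-yl)-2-methylpent-2-en-3-yl]-4,4,5,5-tetramethyl-1,3,2-dioxaborolane | CC(C)=C(B1OC(C)(C)C(C)(C)O1)[C@H](C)c1c(OC)cc2c(c1OC)C=CC(C)(C)O2 | intermediate
16 | potassium [(4S)-4-(5,7-dimethoxy-2,2-dimethyl-2H-chromen-6-yl)-2-methylpent-2-en-3-yl]trifluoroborate | [K+].CC(C)=C([B-](F)(F)F)[C@H](C)c1c(OC)cc2c(c1OC)C=CC(C)(C)O2 | intermediate
17 | N,N-dibenzyl-1-(3-acetyl-2-hydroxy-4-methoxy-6-oxidophenyl)methaniminium (iminium phenoxide; not isolated) | COc1cc([O-])c(C=[N+](Cc2ccccc2)Cc2ccccc2)c(O)c1C(C)=O | intermediate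
18 | 1-{3-[(3S)-1-(dibenzylamino)-3-(5,7-dimethoxy-2,2-dimethyl-2H-chromen-6-yl)-2-(propan-2-ylidene)butyl]-2,4-dihydroxy-6-methoxyphenyl}ethan-1-one (both epimers at the aminated carbon; not isolated) | COc1cc(O)c(C(N(Cc2ccccc2)Cc2ccccc2)C(=C(C)C)[C@H](C)c2c(OC)cc3c(c2OC)C=CC(C)(C)O3)c(O)c1C(C)=O | intermediate
19 | 4-acetyl-5-hydroxy-3-methoxy-6-[(3S)-3-(5,7-dimethoxy-2,2-dimethyl-2H-chromen-6-yl)-2-(propan-2-ylidene)butylidene]cyclohexa-2,4-dien-1-one (oxatriene; not isolated) | COC1=CC(=O)C(=CC(=C(C)C)[C@H](C)c2c(OC)cc3c(c2OC)C=CC(C)(C)O3)C(O)=C1C(C)=O | intermediate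
20 | 1-{5-hydroxy-7-methoxy-3-[(1S)-1-(5,7-dimethoxy-2,2-dimethyl-2H-chromen-6-yl)ethyl]-2,2-dimethyl-2H-chromen-6-yl}ethan-1-one | COc1cc2c(c(O)c1C(C)=O)C=C([C@H](C)c1c(OC)cc3c(c1OC)C=CC(C)(C)O3)C(C)(C)O2 | target

**Step count and risks**

Total step count: 9. Longest linear sequence: 7 (steps 3 to 9).

Steps most likely to fail:

1. Step 9. Transfer of the congested tetrasubstituted alkenyl group from boron to the electron-rich, strongly chelated iminium may be slow, so that protodeboronation of 16 or amine-promoted self-condensation of 4 takes over; closure through the wrong oxygen is a lesser risk. The fallback sets out from 15 and 4 and comes back at 20. 15 is treated with NaOMe and then I2 (THF–MeOH, −78 °C) to give 6-[(2R)-3-iodo-4-methylpent-3-en-2-yl]-5,7-dimethoxy-2,2-dimethyl-2H-chromene F1, and 4 is condensed with TsNHNH2 (MeOH, rt) to N'-[(3-acetyl-2,6-dihydroxy-4-methoxyphenyl)methylidene]-4-methylbenzenesulfonohydrazide F2. The two are joined with Pd2(dba)3, XPhos and LiOtBu in dioxane at 90 °C. The base turns F2 in the flask into 1-[3-(diazomethyl)-2,4-dihydroxy-6-methoxyphenyl]ethan-1-one F3, the alkenylpalladium species from F1 forms a palladium carbene with it, migratory insertion makes C4–C3, and the π-allylpalladium that results is closed by the phenoxide at its dimethyl-substituted end (O1–C2) to give 20. This is the known palladium-catalysed chromene synthesis from salicylaldehyde tosylhydrazones and alkenyl halides, and it does not depend on boron-to-carbon transfer or on the electrophilicity of the aldehyde.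

2. Step 7. The carbenoid may rearrange or decompose before it is captured by the hindered secondary boronic ester, or complex 14 may lose an oxygen ligand instead of undergoing carbon migration. The fallback sets out from 12 and 13 and comes back at 15. A stereoretentive Suzuki–Miyaura coupling of the secondary benzylic boronic ester 12 with one C–Br bond of 13 (Pd(PPh3)4, added PPh3, Ag2O, DME, 85 °C; retention at the benzylic carbon is the known course under these silver oxide conditions) would give 6-[(2R)-3-bromo-4-methylpent-3-en-2-yl]-5,7-dimethoxy-2,2-dimethyl-2H-chromene F4. Bromine–lithium exchange (t-BuLi, THF, −78 °C) and trapping with 2-isopropoxy-4,4,5,5-tetramethyl-1,3,2-dioxaborolane then give 15.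

3. Step 6. Insertion of the twisted, very electron-rich di-ortho-methoxystyrene into CuH may be slow and poorly face-selective, and longer reaction times invite hydroboration of the ring D alkene. The fallback sets out from 10 and comes back at 12, setting the centre by ketone reduction and transferring it to boron.
   - MeMgBr (THF, 0 °C) gives racemic 1-(5,7-dimethoxy-2,2-dimethyl-2H-chromen-6-yl)ethan-1-ol F5.
   - Dess–Martin periodinane gives 1-(5,7-dimethoxy-2,2-dimethyl-2H-chromen-6-yl)ethan-1-one F6.
   - Corey–Bakshi–Shibata reduction ((S)-2-methyl-CBS-oxazaborolidine, BH3·SMe2, THF) gives (1R)-1-(5,7-dimethoxy-2,2-dimethyl-2H-chromen-6-yl)ethan-1-ol F7.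
   - N,N-diisopropylcarbamoyl chloride and Et3N (toluene, reflux) give (1R)-1-(5,7-dimethoxy-2,2-dimethyl-2H-chromen-6-yl)ethyl N,N-diisopropylcarbamate F8.
   - Lithiation–borylation (s-BuLi, Et2O, −78 °C; HBpin; then warming) gives 12. Lithiation and borylation go with retention and the 1,2-hydride shift with inversion, so the R carbamate gives the R boronate.

Further compounds
F1 | step 9 | 6-[(2R)-3-iodo-4-methylpent-3-en-2-yl]-5,7-dimethoxy-2,2-dimethyl-2H-chromene | CC(C)=C(I)[C@H](C)c1c(OC)cc2c(c1OC)C=CC(C)(C)O2
F2 | step 9 | N'-[(3-acetyl-2,6-dihydroxy-4-methoxyphenyl)methylidene]-4-methylbenzenesulfonohydrazide | COc1cc(O)c(C=NNS(=O)(=O)c2ccc(C)cc2)c(O)c1C(C)=O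
F3 | step 9 | 1-[3-(diazomethyl)-2,4-dihydroxy-6-methoxyphenyl]ethan-1-one | COc1cc(O)c(C=[N+]=[N-])c(O)c1C(C)=O
F4 | step 7 | 6-[(2R)-3-bromo-4-methylpent-3-en-2-yl]-5,7-dimethoxy-2,2-dimethyl-2H-chromene | CC(C)=C(Br)[C@H](C)c1c(OC)cc2c(c1OC)C=CC(C)(C)O2
F5 | step 6 | racemic 1-(5,7-dimethoxy-2,2-dimethyl-2H-chromen-6-yl)ethan-1-ol | CC(O)c1c(OC)cc2c(c1OC)C=CC(C)(C)O2
F6 | step 6 | 1-(5,7-dimethoxy-2,2-dimethyl-2H-chromen-6-yl)ethan-1-one | CC(=O)c1c(OC)cc2c(c1OC)C=CC(C)(C)O2
F7 | step 6 | (1R)-1-(5,7-dimethoxy-2,2-dimethyl-2H-chromen-6-yl)ethan-1-ol | C[C@@H](O)c1c(OC)cc2c(c1OC)C=CC(C)(C)O2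
F8 | step 6 | (1R)-1-(5,7-dimethoxy-2,2-dimethyl-2H-chromen-6-yl)ethyl N,N-diisopropylcarbamate | C[C@@H](OC(=O)N(C(C)C)C(C)C)c1c(OC)cc2c(c1OC)C=CC(C)(C)O2
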